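**Strategy.** Ring C is cut at the aryl ether bond O1–C8a. O1 joins the C2 carbinol carbon to C8a of ring A, so the ether can be made from the aryl side while the C2–O bond, and with it the (S) centre, is already present. A palladium-catalysed intramolecular etherification closes ring C in one operation. Its precursor is an open-chain (S)-1-arylpropan-1-ol whose ring A carries the C8a triflate, the C8 prenyl group and two MOM ethers, and whose future C4 oxygen is masked as a TBS ether. C4 is oxidised only afterwards, so no chalcone pathway can erode C2.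

Key step: step 11

Remark: the aldol leaves the future C4 carbon racemic, so 19, 20 and 21 are each a pair of epimers at that carbon with uniform (S) configuration at the carbinol/C2 carbon; they are drawn as the (S)-silyloxy isomer and both converge at ketone 22.
Abbreviations: prenyl = 3-methylbut-2-enyl; MOM = methoxymethyl; TBS = tert-butyldimethylsilyl.

**Ring A fragment**

Step 1
Reactants: 1 2,4,6-trihydroxybenzaldehyde; 2 chloromethyl methyl ether
Product: 3 2-hydroxy-4,6-bis(methoxymethoxy)benzaldehyde
Conditions: MOMCl (2.2 equiv), i-Pr2NEt, CH2Cl2, 0 °C → rt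
Reagents that add atoms: chloromethyl methyl ether, COCCl
Why: O-alkylation (MOM ether formation) should take the para hydroxyl and one ortho hydroxyl, while the second ortho hydroxyl, held in a hydrogen bond to the formyl group, stays free.

Step 2
Reactants: 3 2-hydroxy-4,6-bis(methoxymethoxy)benzaldehyde; 4 3-chloro-3-methylbut-1-yne
Product: 5 2-[(2-methylbut-3-yn-2-yl)oxy]-4,6-bis(methoxymethoxy)benzaldehyde
Conditions: 3-chloro-3-methylbut-1-yne (1.5 equiv), DBU, CuCl2·2H2O (1 mol%), MeCN, 0 °C
Reagents that add atoms: 3-chloro-3-methylbut-1-yne, CC(C)(Cl)C#C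
Why: Copper-catalysed propargylic etherification, in which the tertiary chloride is ionised through a copper acetylide and the DBU phenoxide of the only free hydroxyl is captured at the tertiary carbon.

Step 3
Reactants: 5 2-[(2-methylbut-3-yn-2-yl)oxy]-4,6-bis(methoxymethoxy)benzaldehyde
Product: 6 2-[(2-methylbut-3-en-2-yl)oxy]-4,6-bis(methoxymethoxy)benzaldehyde
Conditions: H2 (1 atm), Pd/CaCO3 poisoned with Pb(OAc)2 (Lindlar catalyst), quinoline, EtOAc, rt
Reagents that add atoms: none
Why: Lindlar semi-hydrogenation should stop at the terminal alkene on the poisoned surface and leave the aryl aldehyde and the MOM acetals untouched.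

Step 4
Reactants: 6 2-[(2-methylbut-3-en-2-yl)oxy]-4,6-bis(methoxymethoxy)benzaldehyde
Product: 8 2-hydroxy-4,6-bis(methoxymethoxy)-3-prenylbenzaldehyde, via ortho-dienone 7 (not isolated)
Conditions: o-xylene, 130 °C
Reagents that add atoms: none
Why: Aromatic Claisen rearrangement, in which the [3,3] shift joins the terminal CH2 to the only unsubstituted ortho carbon, the allyl inversion turns the tertiary ether into a linear prenyl group, and tautomerisation of the dienone frees the phenol on the very oxygen that delivered the prenyl group, which fixes the regiochemistry.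

Step 5
Reactants: 8 2-hydroxy-4,6-bis(methoxymethoxy)-3-prenylbenzaldehyde; 9 trifluoromethanesulfonic anhydride
Product: 10 2-formyl-3,5-bis(methoxymethoxy)-6-prenylphenyl trifluoromethanesulfonate
Conditions: Tf2O (1.2 equiv), pyridine, CH2Cl2, −78 → 0 °C
Reagents that add atoms: trifluoromethanesulfonic anhydride, O=S(=O)(OS(=O)(=O)C(F)(F)F)C(F)(F)F
Why: O-sulfonylation of the phenol in a cold, pyridine-buffered medium should spare the MOM ethers and the prenyl alkene and places the leaving group on the future C8a next to the prenyl group.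

**Ring B fragment**

Step 6
Reactants: 11 3'-bromo-4'-hydroxyacetophenone; 2 chloromethyl methyl ether
Product: 12 1-[3-bromo-4-(methoxymethoxy)phenyl]ethanone
Conditions: MOMCl (1.3 equiv), i-Pr2NEt, CH2Cl2, 0 °C → rt
Reagents that add atoms: chloromethyl methyl ether, COCCl
Why: MOM ether formation on the single phenol gives a group that survives the enolate, borane, carbonate and fluoride steps and is removed together with the ring A MOM ethers at the end.

Step 7
Reactants: 12 1-[3-bromo-4-(methoxymethoxy)phenyl]ethanone; 13 tributyl(3-methylbut-2-enyl)stannane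
Product: 14 1-[4-(methoxymethoxy)-3-prenylphenyl]ethanone
Conditions: Pd(PPh3)4 (5 mol%), DMF, 100 °C
Reagents that add atoms: tributyl(3-methylbut-2-enyl)stannane, CCCC[Sn](CCCC)(CCCC)CC=C(C)C
Why: Stille cross-coupling, in which oxidative addition into the C–Br bond, transfer of the allyl group from tin and reductive elimination at the less substituted allyl terminus should give the linear prenyl arene at a position fixed by the bromide.

**Fragment union and key step**

Step 8
Reactants: 14 1-[4-(methoxymethoxy)-3-prenylphenyl]ethanone; 10 2-formyl-3,5-bis(methoxymethoxy)-6-prenylphenyl trifluoromethanesulfonate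
Product: 16 rac-3-hydroxy-1-[4-(methoxymethoxy)-3-prenylphenyl]-3-[4,6-bis(methoxymethoxy)-3-prenyl-2-(trifluoromethanesulfonyloxy)phenyl]propan-1-one, via lithium enolate 15 (not isolated)
Conditions: LiN(SiMe3)2 (1.05 equiv), THF, −78 °C; then 10, −78 °C; AcOH quench at −78 °C
Reagents that add atoms: none
Why: Lithium enolate aldol addition, in which the methyl ketone enolate should add to the aldehyde at −78 °C much faster than it attacks the triflate sulfur, the cold quench prevents retro-aldol and dehydration, and the new carbinol centre is left uncontrolled because it is oxidised later.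

Step 9
Reactants: 16 rac-aldol; 17 tert-butyldimethylsilyl trifluoromethanesulfonate
Product: 18 rac-3-(tert-butyldimethylsilyloxy)-1-[4-(methoxymethoxy)-3-prenylphenyl]-3-[4,6-bis(methoxymethoxy)-3-prenyl-2-(trifluoromethanesulfonyloxy)phenyl]propan-1-one
Conditions: TBSOTf (1.3 equiv), 2,6-lutidine, CH2Cl2, −78 → −20 °C
Reagents that add atoms: tert-butyldimethylsilyl trifluoromethanesulfonate, CC(C)(C)[Si](C)(C)OS(=O)(=O)C(F)(F)F
Why: Silylation of the hindered benzylic alcohol with the silyl triflate and a hindered pyridine base at low temperature avoids enolisation and beta-elimination and leaves the ketone as the only reducible group.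

Step 10
Reactants: 18 rac-silyloxy ketone
Product: 19 (1S,3S)-3-(tert-butyldimethylsilyloxy)-1-[4-(methoxymethoxy)-3-prenylphenyl]-3-[4,6-bis(methoxymethoxy)-3-prenyl-2-(trifluoromethanesulfonyloxy)phenyl]propan-1-ol (plus its C3 epimer)
Conditions: (R)-Me-CBS oxazaborolidine [(3aR)-1-methyl-3,3-diphenyltetrahydro-1H,3H-pyrrolo[1,2-c][1,3,2]oxazaborole] (0.2 equiv), catecholborane (1.8 equiv), PhMe, −78 → −40 °C; then MeOH
Reagents that add atoms: none
Why: Corey–Bakshi–Shibata reduction, in which the (R)-oxazaborolidine binds the ketone with the aryl group as the large substituent and delivers hydride to the Re face to set the (S) carbinol under catalyst control, while catecholborane at low temperature does not hydroborate the prenyl alkenes.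

Step 11
Reactants: 19 (1S,3S)-carbinol triflate (plus its C3 epimer)
Product: 20 (2S,4S)-4-(tert-butyldimethylsilyloxy)-5,7-bis(methoxymethoxy)-2-[4-(methoxymethoxy)-3-prenylphenyl]-8-prenylchroman (plus its C4 epimer)
Conditions: Pd(OAc)2 (5 mol%), 2-(di-tert-butylphosphino)-1,1'-binaphthyl (7.5 mol%), Cs2CO3 (1.5 equiv), PhMe, 80 °C
Reagents that add atoms: none
Why: Zerovalent palladium, formed in the flask from Pd(OAc)2 and the phosphine, inserts into the C8a–OTf bond, carbonate then deprotonates the palladium-bound C2 hydroxyl to give a seven-membered aryl(alkoxo) chelate of divalent palladium, and C–O reductive elimination forges O1–C8a and releases the catalyst. The closest known reaction type is the Buchwald–Hartwig-type intramolecular etherification of secondary alcohols with aryl halides and sulfonates that delivers chromans. Ring C (six-membered, O1–C2–C3–C4–C4a–C8a) closes by C(sp2)–O reductive elimination from that oxapalladacycle, so neither substitution at C2 nor conjugate addition is involved. No stereocentre is created: the C2–O bond is never broken, hence the (S) configuration set in step 10 is carried into the chroman with retention, and the silyloxy-bearing C4 is a spectator. The step needs reductive elimination to outpace beta-hydride elimination from the benzylic palladium alkoxide and S–O cleavage of the triflate, which the bulky electron-rich di-tert-butyl biaryl phosphine, the weak insoluble base and the favourable chelate size should secure. Chemoselectivity is built into 19, which has one triflate (on the oxygen that delivered the C8 prenyl group), one free hydroxyl and no enolisable carbonyl, so neither a regioisomeric closure nor chalcone formation is possible.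

**Endgame**

Step 12
Reactants: 20 (2S,4S)-silyloxychroman (plus its C4 epimer)
Product: 21 (2S,4S)-5,7-bis(methoxymethoxy)-2-[4-(methoxymethoxy)-3-prenylphenyl]-8-prenylchroman-4-ol (plus its C4 epimer)
Conditions: n-Bu4NF (1.5 equiv), THF, 0 °C → rt; water work-up
Reagents that add atoms: none
Why: Fluoride desilylation is driven by the Si–F bond, and its basic, non-acidic medium avoids ionisation of the electron-rich benzylic C4–O bond and leaves the MOM ethers in place.

Step 13
Reactants: 21 (2S,4S)-flavan-4-ol (plus its C4 epimer)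
Product: 22 (2S)-5,7-bis(methoxymethoxy)-2-[4-(methoxymethoxy)-3-prenylphenyl]-8-prenylchroman-4-one
Conditions: Dess–Martin periodinane (1,1,1-triacetoxy-1,1-dihydro-1,2-benziodoxol-3(1H)-one, 1.5 equiv), pyridine, CH2Cl2, 0 °C → rt
Reagents that add atoms: none
Why: Dess–Martin oxidation of the secondary benzylic alcohol erases the C4 stereocentre so that both epimers converge on one ketone, and the pyridine buffer and absence of base should keep C2 intact (no retro-oxa-Michael opening).

Step 14
Reactants: 22 (2S)-tris-MOM flavanone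
Product: 23 Euchrestaflavanone A, (2S)-5,7-dihydroxy-2-(4-hydroxy-3-prenylphenyl)-8-prenylchroman-4-one
Conditions: 3 M aq. HCl–MeOH (1:4), rt, under argon
Reagents that add atoms: none
Why: Acid-catalysed acetal methanolysis should remove the three aryl MOM ethers at ambient temperature, mild enough to avoid cyclisation of the prenyl groups onto the freed phenols and ring-opening epimerisation at C2, while the freed 5-hydroxyl hydrogen-bonds to the C4 carbonyl.

**Compound list**

1 | 2,4,6-trihydroxybenzaldehyde | O=Cc1c(O)cc(O)cc1O | starting material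
2 | chloromethyl methyl ether (MOMCl) | COCCl | starting material
3 | 2-hydroxy-4,6-bis(methoxymethoxy)benzaldehyde | O=Cc1c(O)cc(OCOC)cc1OCOC | intermediate
4 | 3-chloro-3-methylbut-1-yne | CC(C)(Cl)C#C | starting material
5 | 2-[(2-methylbut-3-yn-2-yl)oxy]-4,6-bis(methoxymethoxy)benzaldehyde | O=Cc1c(OC(C)(C)C#C)cc(OCOC)cc1OCOC | intermediate
6 | 2-[(2-methylbut-3-en-2-yl)oxy]-4,6-bis(methoxymethoxy)benzaldehyde | O=Cc1c(OC(C)(C)C=C)cc(OCOC)cc1OCOC | intermediate
7 | 2-formyl-3,5-bis(methoxymethoxy)-6-(3-methylbut-2-enyl)cyclohexa-2,4-dien-1-one (racemic, transient) | O=CC1=C(OCOC)C=C(OCOC)C(CC=C(C)C)C1=O | intermediate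
8 | 2-hydroxy-4,6-bis(methoxymethoxy)-3-(3-methylbut-2-enyl)benzaldehyde | O=Cc1c(O)c(CC=C(C)C)c(OCOC)cc1OCOC | intermediate
9 | trifluoromethanesulfonic anhydride | O=S(=O)(OS(=O)(=O)C(F)(F)F)C(F)(F)F | starting material
10 | 2-formyl-3,5-bis(methoxymethoxy)-6-(3-methylbut-2-enyl)phenyl trifluoromethanesulfonate | O=Cc1c(OS(=O)(=O)C(F)(F)F)c(CC=C(C)C)c(OCOC)cc1OCOC | intermediate
11 | 3'-bromo-4'-hydroxyacetophenone | CC(=O)c1ccc(O)c(Br)c1 | starting material
12 | 1-[3-bromo-4-(methoxymethoxy)phenyl]ethanone | CC(=O)c1ccc(OCOC)c(Br)c1 | intermediate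
13 | tributyl(3-methylbut-2-enyl)stannane | CCCC[Sn](CCCC)(CCCC)CC=C(C)C | starting material
14 | 1-[4-(methoxymethoxy)-3-(3-methylbut-2-enyl)phenyl]ethanone | CC(=O)c1ccc(OCOC)c(CC=C(C)C)c1 | intermediate
15 | lithium 1-[4-(methoxymethoxy)-3-(3-methylbut-2-enyl)phenyl]ethenolate | C=C(O[Li])c1ccc(OCOC)c(CC=C(C)C)c1 | intermediate
16 | rac-3-hydroxy-1-[4-(methoxymethoxy)-3-prenylphenyl]-3-[4,6-bis(methoxymethoxy)-3-prenyl-2-(trifluoromethanesulfonyloxy)phenyl]propan-1-one | CC(C)=CCc1cc(ccc1OCOC)C(=O)CC(O)c1c(OS(=O)(=O)C(F)(F)F)c(CC=C(C)C)c(OCOC)cc1OCOC | intermediate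
17 | tert-butyldimethylsilyl trifluoromethanesulfonate | CC(C)(C)[Si](C)(C)OS(=O)(=O)C(F)(F)F | starting material
18 | rac-3-(tert-butyldimethylsilyloxy)-1-[4-(methoxymethoxy)-3-prenylphenyl]-3-[4,6-bis(methoxymethoxy)-3-prenyl-2-(trifluoromethanesulfonyloxy)phenyl]propan-1-one | CC(C)=CCc1cc(ccc1OCOC)C(=O)CC(O[Si](C)(C)C(C)(C)C)c1c(OS(=O)(=O)C(F)(F)F)c(CC=C(C)C)c(OCOC)cc1OCOC | intermediate
19 | (1S,3S)-3-(tert-butyldimethylsilyloxy)-1-[4-(methoxymethoxy)-3-prenylphenyl]-3-[4,6-bis(methoxymethoxy)-3-prenyl-2-(trifluoromethanesulfonyloxy)phenyl]propan-1-ol, carried together with its (1S,3R) epimer | CC(C)=CCc1cc(ccc1OCOC)[C@@H](O)C[C@H](O[Si](C)(C)C(C)(C)C)c1c(OS(=O)(=O)C(F)(F)F)c(CC=C(C)C)c(OCOC)cc1OCOC | intermediate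
20 | (2S,4S)-4-(tert-butyldimethylsilyloxy)-5,7-bis(methoxymethoxy)-2-[4-(methoxymethoxy)-3-prenylphenyl]-8-prenylchroman, carried together with its (2S,4R) epimer | CC(C)=CCc1cc([C@@H]2C[C@H](O[Si](C)(C)C(C)(C)C)c3c(OCOC)cc(OCOC)c(CC=C(C)C)c3O2)ccc1OCOC | intermediate
21 | (2S,4S)-5,7-bis(methoxymethoxy)-2-[4-(methoxymethoxy)-3-prenylphenyl]-8-prenylchroman-4-ol, carried together with its (2S,4R) epimer | CC(C)=CCc1cc([C@@H]2C[C@H](O)c3c(OCOC)cc(OCOC)c(CC=C(C)C)c3O2)ccc1OCOC | intermediate
22 | (2S)-5,7-bis(methoxymethoxy)-2-[4-(methoxymethoxy)-3-prenylphenyl]-8-prenylchroman-4-one | CC(C)=CCc1cc([C@@H]2CC(=O)c3c(OCOC)cc(OCOC)c(CC=C(C)C)c3O2)ccc1OCOC | intermediate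
23 | Euchrestaflavanone A, (2S)-5,7-dihydroxy-2-[4-hydroxy-3-(3-methylbut-2-enyl)phenyl]-8-(3-methylbut-2-enyl)chroman-4-one | CC(C)=CCc1cc([C@@H]2CC(=O)c3c(O)cc(O)c(CC=C(C)C)c3O2)ccc1O | target

**Step count.** 14 steps in total; the longest linear sequence is 12 steps (steps 1–5 and 8–14, from 1 to 23); the ring B branch (steps 6–7) joins at step 8.

**Steps most likely to fail**

1. Step 11 (ring closure). Oxidative addition into the doubly ortho-flanked, electron-rich C8a–OTf bond may be slow. Base-mediated S–O cleavage of the triflate, beta-hydride elimination from the palladium alkoxide (carbinol oxidation with hydrodetriflation) or silyl migration between the two oxygens could then compete with reductive elimination.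
 Fallback, from 18 back to 20: the ether would be closed from the other side, at C2–O1, with inversion. Ketone 18 would be reduced with the enantiomeric (S)-Me-CBS oxazaborolidine and catecholborane to (1R,3S)-3-(tert-butyldimethylsilyloxy)-1-[4-(methoxymethoxy)-3-prenylphenyl]-3-[4,6-bis(methoxymethoxy)-3-prenyl-2-(trifluoromethanesulfonyloxy)phenyl]propan-1-ol F1 (with its C3 epimer). The triflate would be cleaved with Et4NOH in dioxane at rt to (1R,3S)-3-(tert-butyldimethylsilyloxy)-3-[2-hydroxy-4,6-bis(methoxymethoxy)-3-prenylphenyl]-1-[4-(methoxymethoxy)-3-prenylphenyl]propan-1-ol F2. Mitsunobu cyclisation (PPh3, diisopropyl azodicarboxylate, THF, 0 °C) should then displace the activated benzylic oxygen by the phenol with inversion and return to 20. This is held in reserve because ionisation of the para-alkoxybenzylic oxyphosphonium could erode the configuration.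

2. Step 2 (with its follow-up, step 4). O-alkylation of the chelated, flanked phenoxide by the tertiary electrophile may be sluggish and lose out to elimination of the chloride. In step 4 the tertiary ether could ionise thermally and shed the allyl unit instead of rearranging.
 Fallback, from 1 back to 8: 2,4,6-trihydroxybenzaldehyde 1 would be C-prenylated directly with prenyl bromide and DBU in THF (0 °C → rt) to 2,4,6-trihydroxy-3-(3-methylbut-2-enyl)benzaldehyde F3. Bis-MOM protection (MOMCl, i-Pr2NEt, CH2Cl2, 0 °C) should then take the para hydroxyl and the less hindered ortho hydroxyl and leave the chelated hydroxyl next to the prenyl group free, which is 8. The position of the free hydroxyl would have to be proven before triflation, since this route lacks the built-in regiocontrol of the Claisen sequence.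

3. Step 14 (global MOM removal). Under Brønsted acid a freed phenol may add across its neighbouring prenyl double bond (dimethylchroman formation), and acid-promoted opening and reclosure of ring C may erode C2.
 Fallback, from 22 back to 23: the aryl MOM ethers would be exchanged for silyl ethers without protic acid, using Me3SiOTf and 2,2'-bipyridyl in CH2Cl2 at 0 °C, to give (2S)-5,7-bis(trimethylsilyloxy)-2-[4-(trimethylsilyloxy)-3-prenylphenyl]-8-prenylchroman-4-one F4. Hydrolysis of the labile aryl silyl ethers with water in THF at rt should then give 23.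

**Further compounds**

F1 | step 11 | (1R,3S)-3-(tert-butyldimethylsilyloxy)-1-[4-(methoxymethoxy)-3-prenylphenyl]-3-[4,6-bis(methoxymethoxy)-3-prenyl-2-(trifluoromethanesulfonyloxy)phenyl]propan-1-ol (with its C3 epimer) | CC(C)=CCc1cc(ccc1OCOC)[C@H](O)C[C@H](O[Si](C)(C)C(C)(C)C)c1c(OS(=O)(=O)C(F)(F)F)c(CC=C(C)C)c(OCOC)cc1OCOC
F2 | step 11 | (1R,3S)-3-(tert-butyldimethylsilyloxy)-3-[2-hydroxy-4,6-bis(methoxymethoxy)-3-prenylphenyl]-1-[4-(methoxymethoxy)-3-prenylphenyl]propan-1-ol (with its C3 epimer) | CC(C)=CCc1cc(ccc1OCOC)[C@H](O)C[C@H](O[Si](C)(C)C(C)(C)C)c1c(O)c(CC=C(C)C)c(OCOC)cc1OCOC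
F3 | step 2 | 2,4,6-trihydroxy-3-(3-methylbut-2-enyl)benzaldehyde | O=Cc1c(O)cc(O)c(CC=C(C)C)c1O
F4 | step 14 | (2S)-5,7-bis(trimethylsilyloxy)-2-[4-(trimethylsilyloxy)-3-prenylphenyl]-8-prenylchroman-4-one | CC(C)=CCc1cc([C@@H]2CC(=O)c3c(O[Si](C)(C)C)cc(O[Si](C)(C)C)c(CC=C(C)C)c3O2)ccc1O[Si](C)(C)C
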